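The numbers in the tables are simulated for substances that don't exist; the scatter is artificial.

I decide to reckon no rate here but one share, since the flasks asked about differ in their charge of E.

common to all: G 20 mM; L 0.5 mol% (in portions, 3)

| flask | E | remark | time |
|---|---|---|---|
| beta | 1.8 mM | run made earlier; portions every 10 h |  |
| epsilon | 16 mM | run made earlier; portions every 10 h |  |
| Wednesday's | 1.20 mM | the portions of L follow each other after 10 h, the first at the start | 30 h |
| Monday's | 3.00 mM | the portions of L follow each other after 10 h, the first at the start | 30 h |
| Sunday's | 10.0 mM | the portions of L follow each other after 10 h, the first at the start | 30 h |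

- beta (time / h: Q / %, G / %): 4.00: 9.9, 82.2; 8.00: 16.0, 72.2; 12.0: 24.1, 62.0; 15.0: 28.0, 55.9; 20.0: 32.1, 50.0
- epsilon (time / h: Q / %, G / %): 2.00: 4.5, 64.9; 5.00: 8.3, 42.8; 10.0: 11.5, 26.5; 15.0: 13.0, 18.5; 20.0: 12.6, 14.9

(each reading ± 0.5 percentage points)

- "hardly changes" means that all values lie within two and a half points (for a concentration: within two and a half percent of the largest)

* [Q] at the end for Wednesday's, Monday's, Sunday's, in this order
* how the row runs (rises all the way / falls all the way / hardly changes / falls, then rises / rises, then falls)

The epsilon run comes first: between 15.0 h and 20.0 h its cQ stays within the scatter, 13.0% and then 12.6%, but its cG still falls from 18.5% to 14.9%, so its ratio cQ/cG is still moving, from 0.703 to 0.846, and this last reading is no settled balance; I take it as a rough working stand-in for one, where the symmetric case of G and Q equally favoured would read 1. But G and Q do not add up: in the beta run at 20.0 h a gap of 17.9% of the charge is missing, and E, taken one for one with G, would account for 9.00% of the charge, so I suppose a further unseen form beside Q, which this reading puts at 0.277 of cQ. Together these give 0.407, and this number is the Q share, cQ over the sum of cG, cQ and the unseen form at balance; an even split over the three forms would be a third, so by this reading Q stands above the statistical zero. Taking E as the limiting reagent of the side route, I expect the pool to be the charge of G minus the charge of E, and my reckoning, share times pool, gives 7.64 mM, 6.91 mM and 4.07 mM. The forecast, with its side route “using about 2 G per E”, says 9 mM, 7.2 mM and 3.4 mM, so falls all the way, which is higher than mine for Wednesday's and lower for Sunday's.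

The flask gives 7.35 mM, 6.66 mM and 4.11 mM, so falls all the way.

    G + L ⇌ Q + L, rate k1*[G]*[L] forward; the back reaction follows from the equilibrium constant (K = 0.840, k = 14.4 M⁻¹ min⁻¹)
    Q ⇌ J (K = 0.350, k = 3.01 × 10⁻⁴ min⁻¹)
    J + L ⇌ G + L, rate k3*[L]*[J] forward; the back reaction follows from the equilibrium constant (k = 9.44 M⁻¹ min⁻¹)
    G + E → X (k = 0.236 M⁻¹ min⁻¹)

In Wednesday's flask the relaxation half-life of Q and J by the step between them alone, both ways together, is 9.95 h, shorter than the 30 h of the run, and reading that flask at 300 h instead makes no difference to its cQ. Wednesday's ends with X at 5.97% and a Q share of 0.391, while Sunday's, with X at 48.3% of the G charged, ends with a Q share of 0.397.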